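The flavanone is disconnected at the aryl–oxygen bond O1–C8a of ring C. The feature exploited is that O1 sits between the sole stereocentre C2 and the sp2 carbon C8a of ring A. The C2–O1 bond can therefore be taken enantiopure from an epoxide and left alone, while the achiral O1–C8a bond is made last. A copper-catalysed intramolecular O-arylation thus closes ring C in one operation without touching C2. Its precursor is an (S)-benzylic alcohol of ring B whose CH2 group hangs on a 1,3-dithiane (masked C4) that also carries a 2-bromo-4,6-bis(silyloxy)phenyl ring A. Thioacetal hydrolysis and buffered fluoride then complete the synthesis.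

Key step: step 12

Remark: flavanone numbering is used (O1, C2, C3, C4, C4a, C5 to C8, C8a; ring B primed). ArB stands for the 4-methoxy-3-(3-methylbut-2-enyl)-5-[(E)-3-methyl-3-(triethylsilyloxy)but-1-enyl]phenyl group.

Step 1
Reactants: 1 3-bromo-4-hydroxybenzaldehyde
Product: 2 3-bromo-4-hydroxy-5-iodobenzaldehyde
Conditions: NIS (1.05 equiv), TFA (cat.), MeCN, rt
Reagents that add atoms: N-iodosuccinimide, O=C1CCC(=O)N1I
Why: Electrophilic aromatic iodination, in which the phenol directs ortho/para, the para position holds the formyl group and one ortho position the bromine, so only C5 is open and two halogens of different reactivity result for two successive couplings.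

Step 2
Reactants: 2 3-bromo-4-hydroxy-5-iodobenzaldehyde
Product: 3 3-bromo-5-iodo-4-methoxybenzaldehyde
Conditions: MeI, K2CO3, DMF, rt
Reagents that add atoms: iodomethane, CI
Why: Williamson ether synthesis on an acidic, doubly ortho-halogenated phenoxide fixes the 4'-methoxy group before any palladium chemistry.

Step 3
Reactants: 3 3-bromo-5-iodo-4-methoxybenzaldehyde; 4 2-methylbut-3-en-2-ol
Product: 5 3-bromo-5-[(E)-3-hydroxy-3-methylbut-1-enyl]-4-methoxybenzaldehyde
Conditions: Pd(OAc)2 (3 mol%), Bu4NCl, NaHCO3, DMF, 50 °C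
Reagents that add atoms: none
Why: Mizoroki–Heck reaction under ligand-free Jeffery conditions, in which zerovalent palladium inserts into C–I much faster than into C–Br at this temperature, syn insertion and syn β-hydride elimination give the E-alkene, and the quaternary carbinol carbon has no hydrogen through which a ketone could form.

Step 4
Reactants: 5 3-bromo-5-[(E)-3-hydroxy-3-methylbut-1-enyl]-4-methoxybenzaldehyde
Product: 6 3-bromo-4-methoxy-5-[(E)-3-methyl-3-(triethylsilyloxy)but-1-enyl]benzaldehyde
Conditions: TESOTf, 2,6-lutidine, CH2Cl2, −78 → 0 °C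
Reagents that add atoms: triethylsilyl trifluoromethanesulfonate, CC[Si](CC)(CC)OS(=O)(=O)C(F)(F)F
Why: Silylation of a tertiary alcohol with a silyl triflate and a hindered pyridine removes the only acidic proton of ring B ahead of the ylide, carbanion and copper steps, and the group leaves at the end with the same fluoride that frees the phenols.

Step 5
Reactants: 6 3-bromo-4-methoxy-5-[(E)-3-methyl-3-(triethylsilyloxy)but-1-enyl]benzaldehyde; 7 tributyl(3-methylbut-2-enyl)stannane
Product: 8 ArB-carbaldehyde = 4-methoxy-3-(3-methylbut-2-enyl)-5-[(E)-3-methyl-3-(triethylsilyloxy)but-1-enyl]benzaldehyde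
Conditions: Pd(PPh3)4 (5 mol%), DMF, 90 °C, degassed
Reagents that add atoms: none
Why: Migita–Kosugi–Stille coupling under neutral conditions that spare aldehyde and silyl ether, in which the aryl(η3-prenyl)palladium intermediate reductively eliminates at its unsubstituted terminus to give the linear prenyl arene, and its place after the Heck step keeps the prenyl alkene away from palladium hydride.

Step 6
Reactants: 8 ArB-carbaldehyde
Product: 9 racemic 2-ArB-oxirane
Conditions: Me3SI, NaH, DMSO–THF, 0 °C → rt
Reagents that add atoms: trimethylsulfonium iodide, C[S+](C)C.[I-]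
Why: Corey–Chaykovsky epoxidation, in which the ylide adds to the non-enolisable aldehyde and the betaine closes with loss of dimethyl sulfide, leaving both alkenes untouched.

Step 7
Reactants: 9 racemic 2-ArB-oxirane
Product: 10 (R)-2-ArB-oxirane
Conditions: (R,R)-(salen)Co(OAc) (2 mol%, from (R,R)-(salen)Co, AcOH, air; salen = N,N'-bis(3,5-di-tert-butylsalicylidene)cyclohexane-1,2-diaminate), H2O (0.55 equiv), THF, 0 °C → rt; chromatography on Et3N-washed silica
Reagents that add atoms: none
Why: Jacobsen hydrolytic kinetic resolution, established for styrene oxides, sets C2 because the catalyst enantiomer chosen delivers water to the CH2 of the (S)-epoxide much faster, so that running slightly past half conversion should leave the (R)-epoxide in high enantiomeric purity, while the 4'-methoxy group, twisted out of conjugation by its two ortho neighbours, gives little help to unselective benzylic opening.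

Step 8
Reactants: 11 5-bromoresorcinol
Product: 13 2-bromo-4,6-dihydroxybenzaldehyde, via iminium dichlorophosphate 12 (not isolated)
Conditions: POCl3, DMF, MeCN, 0 °C → rt; then H2O, 50 °C
Reagents that add atoms: N,N-dimethylformamide, CN(C)C=O; water, O
Why: Vilsmeier–Haack formylation attacks para to one hydroxyl and ortho to the other (the carbon next to bromine) and not the crowded carbon between both hydroxyls, as orcinol does, which sets CHO, Br and the two oxygens in the ring A pattern.

Step 9
Reactants: 13 2-bromo-4,6-dihydroxybenzaldehyde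
Product: 14 2-bromo-4,6-bis(triisopropylsilyloxy)benzaldehyde
Conditions: TIPSOTf (2.5 equiv), 2,6-lutidine, CH2Cl2, 0 °C → rt
Reagents that add atoms: triisopropylsilyl trifluoromethanesulfonate, CC(C)[Si](C(C)C)(C(C)C)OS(=O)(=O)C(F)(F)F
Why: A silyl triflate with a hindered base silylates both phenols, the hydrogen-bonded one included, and triisopropylsilyl is chosen because its bulk screens the two ring A hydrogens from metalation, disfavours an O-to-C silyl shift onto the later dithiane carbanion and withstands anhydrous carbonate, yet still leaves with buffered fluoride.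

Step 10
Reactants: 14 2-bromo-4,6-bis(triisopropylsilyloxy)benzaldehyde; 15 propane-1,3-dithiol
Product: 16 2-[2-bromo-4,6-bis(triisopropylsilyloxy)phenyl]-1,3-dithiane
Conditions: BF3·OEt2 (0.3 equiv), CH2Cl2, −20 → 0 °C
Reagents that add atoms: none
Why: Lewis-acid-catalysed thioacetalisation of an aromatic aldehyde, which aryl silyl ethers tolerate because they are far more stable to acid than to base.

Step 11
Reactants: 16 2-[2-bromo-4,6-bis(triisopropylsilyloxy)phenyl]-1,3-dithiane; 10 (R)-2-ArB-oxirane
Product: 18 2-[2-bromo-4,6-bis(triisopropylsilyloxy)phenyl]-2-[(2S)-2-hydroxy-2-ArB-ethyl]-1,3-dithiane, via 2-lithio-1,3-dithiane 17 (not isolated)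
Conditions: 16 (1.2 equiv), LDA (1.1 equiv), THF–DMPU, −78 → −20 °C; then 10 (1.0 equiv), −20 °C → rt; aq. NH4Cl
Reagents that add atoms: none
Why: Corey–Seebach umpolung with epoxide opening, a reaction type known for doubly ortho-substituted 2-aryl-1,3-dithianes and styrene oxides, run here with a lithium amide in place of an alkyllithium so that the dithiane C–H is removed without bromine–lithium exchange; the carbanion attacks the unsubstituted CH2 in an SN2 sense, and since no bond at the stereocentre is touched the (R)-epoxide becomes the (S)-alcohol, the descriptor changing only because CH2 drops below aryl in the priority order.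

Step 12
Reactants: 18 2-[2-bromo-4,6-bis(triisopropylsilyloxy)phenyl]-2-[(2S)-2-hydroxy-2-ArB-ethyl]-1,3-dithiane
Product: 19 (2S)-2-ArB-5,7-bis(triisopropylsilyloxy)spiro[chromane-4,2'-[1,3]dithiane]
Conditions: CuI (20 mol%), 3,4,7,8-tetramethyl-1,10-phenanthroline (40 mol%), Cs2CO3 (2 equiv), 4 Å MS, toluene, 110 °C, argon
Reagents that add atoms: none
Why: After deprotonation by carbonate, the ligated monovalent copper alkoxide inserts into the neighbouring C8a–Br bond, and the resulting seven-membered trivalent copper chelate collapses by reductive elimination to the O1–C8a bond. The closest known reaction type is the intramolecular Ullmann-type O-arylation of secondary alcohols with aryl bromides that delivers chromans. Ring C closes as a six-membered ring by ipso substitution at C8a, helped by the fully substituted C4, which folds the chain towards the arene (gem-disubstituent effect). No stereocentre is created, and C2 keeps its S configuration since none of its four bonds takes part in the coupling. The chemoselectivity required is built into the substrate: there is one free hydroxyl and one carbon–halogen bond, both silyloxy groups are meta to C8a and so do not enrich that carbon, the thioacetal at C4 closes off the retro-aldol cleavage and dehydration that a hydroxy ketone would undergo in hot base, and copper alkoxides are much less prone than palladium alkoxides to β-hydride loss at the benzylic C2–H. The chelating diamine is used in excess over a raised copper loading to outbid the two thioether sulfurs, and molecular sieves keep hydroxide away from the aryl silyl ethers.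

Step 13
Reactants: 19 (2S)-2-ArB-5,7-bis(triisopropylsilyloxy)spiro[chromane-4,2'-[1,3]dithiane]
Product: 20 (2S)-2-ArB-5,7-bis(triisopropylsilyloxy)chroman-4-one
Conditions: MeI (excess), CaCO3, MeCN–H2O, 45 °C, dark
Reagents that add atoms: water, O
Why: Alkylative thioacetal hydrolysis, in which S-methylation makes sulfur a leaving group, the electron-rich ring A stabilises the thionium ion and water captures it, so that no oxidant or thiophilic heavy metal meets the prenyl and styryl alkenes and CaCO3 takes up the HI that would endanger the tertiary allylic C–O bond.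

Step 14
Reactants: 20 (2S)-2-ArB-5,7-bis(triisopropylsilyloxy)chroman-4-one
Product: 21 (2S)-5,7-dihydroxy-2-{3-[(E)-3-hydroxy-3-methylbut-1-enyl]-4-methoxy-5-(3-methylbut-2-enyl)phenyl}chroman-4-one (target)
Conditions: Bu4NF–AcOH (1:1, excess), THF, 0 °C → rt
Reagents that add atoms: none
Why: Fluoride-induced desilylation removes all three silyl groups in one operation, and the acetic acid buffer protonates each phenoxide at once, so that neither base-induced ring opening to the chalcone (loss of C2 configuration) nor acid ionisation of the tertiary allylic alcohol should occur.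

Compound list
1 | 3-bromo-4-hydroxybenzaldehyde | O=Cc1ccc(O)c(Br)c1 | starting material
2 | 3-bromo-4-hydroxy-5-iodobenzaldehyde | O=Cc1cc(Br)c(O)c(I)c1 | intermediate
3 | 3-bromo-5-iodo-4-methoxybenzaldehyde | COc1c(Br)cc(C=O)cc1I | intermediate
4 | 2-methylbut-3-en-2-ol | CC(C)(O)C=C | starting material
5 | 3-bromo-5-[(E)-3-hydroxy-3-methylbut-1-enyl]-4-methoxybenzaldehyde | COc1c(Br)cc(C=O)cc1/C=C/C(C)(C)O | intermediate
6 | 3-bromo-4-methoxy-5-[(E)-3-methyl-3-(triethylsilyloxy)but-1-enyl]benzaldehyde | CC[Si](CC)(CC)OC(C)(C)/C=C/c1cc(C=O)cc(Br)c1OC | intermediate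
7 | tributyl(3-methylbut-2-enyl)stannane | CCCC[Sn](CCCC)(CCCC)CC=C(C)C | starting material
8 | 4-methoxy-3-(3-methylbut-2-enyl)-5-[(E)-3-methyl-3-(triethylsilyloxy)but-1-enyl]benzaldehyde | CC[Si](CC)(CC)OC(C)(C)/C=C/c1cc(C=O)cc(CC=C(C)C)c1OC | intermediate
9 | racemic 2-ArB-oxirane | CC[Si](CC)(CC)OC(C)(C)/C=C/c1cc(C2CO2)cc(CC=C(C)C)c1OC | intermediate
10 | (R)-2-ArB-oxirane | CC[Si](CC)(CC)OC(C)(C)/C=C/c1cc([C@@H]2CO2)cc(CC=C(C)C)c1OC | intermediate
11 | 5-bromoresorcinol | Oc1cc(O)cc(Br)c1 | starting material
12 | N-(2-bromo-4,6-dihydroxybenzylidene)-N-methylmethanaminium dichlorophosphate | C[N+](C)=Cc1c(O)cc(O)cc1Br.[O-]P(=O)(Cl)Cl | intermediate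
13 | 2-bromo-4,6-dihydroxybenzaldehyde | O=Cc1c(O)cc(O)cc1Br | intermediate
14 | 2-bromo-4,6-bis(triisopropylsilyloxy)benzaldehyde | O=Cc1c(Br)cc(O[Si](C(C)C)(C(C)C)C(C)C)cc1O[Si](C(C)C)(C(C)C)C(C)C | intermediate
15 | propane-1,3-dithiol | SCCCS | starting material
16 | 2-[2-bromo-4,6-bis(triisopropylsilyloxy)phenyl]-1,3-dithiane | Brc1cc(O[Si](C(C)C)(C(C)C)C(C)C)cc(O[Si](C(C)C)(C(C)C)C(C)C)c1C1SCCCS1 | intermediate
17 | 2-[2-bromo-4,6-bis(triisopropylsilyloxy)phenyl]-2-lithio-1,3-dithiane | [Li]C1(SCCCS1)c1c(Br)cc(O[Si](C(C)C)(C(C)C)C(C)C)cc1O[Si](C(C)C)(C(C)C)C(C)C | intermediate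
18 | 2-[2-bromo-4,6-bis(triisopropylsilyloxy)phenyl]-2-[(2S)-2-hydroxy-2-ArB-ethyl]-1,3-dithiane | CC[Si](CC)(CC)OC(C)(C)/C=C/c1cc(cc(CC=C(C)C)c1OC)[C@@H](O)CC1(SCCCS1)c1c(Br)cc(O[Si](C(C)C)(C(C)C)C(C)C)cc1O[Si](C(C)C)(C(C)C)C(C)C | intermediate
19 | (2S)-2-ArB-5,7-bis(triisopropylsilyloxy)spiro[chromane-4,2'-[1,3]dithiane] | CC[Si](CC)(CC)OC(C)(C)/C=C/c1cc(cc(CC=C(C)C)c1OC)[C@@H]1CC2(SCCCS2)c2c(O1)cc(O[Si](C(C)C)(C(C)C)C(C)C)cc2O[Si](C(C)C)(C(C)C)C(C)C | intermediate
20 | (2S)-2-ArB-5,7-bis(triisopropylsilyloxy)chroman-4-one | CC[Si](CC)(CC)OC(C)(C)/C=C/c1cc(cc(CC=C(C)C)c1OC)[C@@H]1CC(=O)c2c(O1)cc(O[Si](C(C)C)(C(C)C)C(C)C)cc2O[Si](C(C)C)(C(C)C)C(C)C | intermediate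
21 | (2S)-5,7-dihydroxy-2-{3-[(E)-3-hydroxy-3-methylbut-1-enyl]-4-methoxy-5-(3-methylbut-2-enyl)phenyl}chroman-4-one | COc1c(/C=C/C(C)(C)O)cc([C@@H]2CC(=O)c3c(O)cc(O)cc3O2)cc1CC=C(C)C | target

Total step count: 14
Longest linear sequence: 11 (steps 1 to 7, then 11 to 14)

Steps most likely to fail

1. Step 12.
- **What may go wrong:** the two thioether sulfurs may displace the diamine ligand from copper so that turnover stalls. The prolonged heating with carbonate then strips aryl silyl groups.
- **Fallback:** it sets out from 18 and comes back at 20. It takes the sulfur out before ring closure without ever exposing a hydroxy ketone to hot base.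
- MeI, CaCO3 and aqueous MeCN convert 18 into the (3S)-hydroxy ketone F1.
- NaBH4 in MeOH–THF at 0 °C reduces it to the (3S)-1,3-diol F2. Both epimers at the future C4 are acceptable, since that centre is oxidised later.
- The copper conditions of step 12 then close ring C to the (2S)-flavan-4-ol F3. The C4 hydroxyl cannot compete, because its arylation would need a four-membered ring.
- Dess–Martin periodinane with NaHCO3 in CH2Cl2 oxidises C4 and gives 20.

2. Step 11.
- **What may go wrong:** the amide base may deprotonate the crowded, electron-rich aryl dithiane slowly or incompletely. Ring metalation with loss of bromide, an O-to-C silyl shift, and sluggish or benzylic attack on the epoxide are further risks.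
- **Fallback:** it sets out from 14 and 8 and comes back at 18. It uses neither a dithiane carbanion nor an epoxide.
- Lithiated trimethylsilyldiazomethane (Colvin rearrangement) homologates 14 to the aryl acetylene F4.
- The lithium acetylide of F4 is made with LiN(SiMe3)2, which leaves C–Br alone. It adds to aldehyde 8 to give the racemic propargylic alcohol F5.
- MnO2 gives the ynone F6.
- Double conjugate addition of propane-1,3-dithiol 15 (NaOMe, MeOH–CH2Cl2, −10 °C) places both sulfurs on the β-carbon and gives the β-keto dithiane F7.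
- Corey–Bakshi–Shibata reduction with the (R)-methyl oxazaborolidine and catecholborane at low temperature gives 18. The aryl group acts as the large substituent, and catecholborane is chosen to spare the alkenes.

3. Step 7.
- **What may go wrong:** unselective opening at the benzylic carbon and Lewis-acid-induced rearrangement of an electron-rich aryl oxirane to the aldehyde would erode both the selectivity of the resolution and the recovery of epoxide.
- **Fallback:** it sets out from 8 and comes back at 10. It replaces resolution by asymmetric reduction.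
- Chloromethyllithium (ClCH2I, MeLi·LiBr, THF, −78 °C, acetic acid quench at −78 °C) adds to 8 to give the racemic chlorohydrin F8.
- Dess–Martin periodinane gives the chloromethyl ketone F9.
- Noyori asymmetric transfer hydrogenation with RuCl[(S,S)-TsDPEN](p-cymene) in HCO2H–Et3N gives the (R)-chlorohydrin F10.
- K2CO3 in MeOH closes F10 to 10, with the C–O bond of the stereocentre untouched.

Further compounds
F1 | step 12 | (3S)-1-[2-bromo-4,6-bis(triisopropylsilyloxy)phenyl]-3-hydroxy-3-ArB-propan-1-one | CC[Si](CC)(CC)OC(C)(C)/C=C/c1cc(cc(CC=C(C)C)c1OC)[C@@H](O)CC(=O)c1c(Br)cc(O[Si](C(C)C)(C(C)C)C(C)C)cc1O[Si](C(C)C)(C(C)C)C(C)C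
F2 | step 12 | (3S)-1-[2-bromo-4,6-bis(triisopropylsilyloxy)phenyl]-3-ArB-propane-1,3-diol, both C1 epimers | CC[Si](CC)(CC)OC(C)(C)/C=C/c1cc(cc(CC=C(C)C)c1OC)[C@@H](O)CC(O)c1c(Br)cc(O[Si](C(C)C)(C(C)C)C(C)C)cc1O[Si](C(C)C)(C(C)C)C(C)C
F3 | step 12 | (2S)-2-ArB-5,7-bis(triisopropylsilyloxy)chroman-4-ol, both C4 epimers | CC[Si](CC)(CC)OC(C)(C)/C=C/c1cc(cc(CC=C(C)C)c1OC)[C@@H]1CC(O)c2c(O1)cc(O[Si](C(C)C)(C(C)C)C(C)C)cc2O[Si](C(C)C)(C(C)C)C(C)C
F4 | step 11 | 1-bromo-2-ethynyl-3,5-bis(triisopropylsilyloxy)benzene | C#Cc1c(Br)cc(O[Si](C(C)C)(C(C)C)C(C)C)cc1O[Si](C(C)C)(C(C)C)C(C)C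
F5 | step 11 | racemic 3-[2-bromo-4,6-bis(triisopropylsilyloxy)phenyl]-1-ArB-prop-2-yn-1-ol | CC[Si](CC)(CC)OC(C)(C)/C=C/c1cc(cc(CC=C(C)C)c1OC)C(O)C#Cc1c(Br)cc(O[Si](C(C)C)(C(C)C)C(C)C)cc1O[Si](C(C)C)(C(C)C)C(C)C
F6 | step 11 | 3-[2-bromo-4,6-bis(triisopropylsilyloxy)phenyl]-1-ArB-prop-2-yn-1-one | CC[Si](CC)(CC)OC(C)(C)/C=C/c1cc(cc(CC=C(C)C)c1OC)C(=O)C#Cc1c(Br)cc(O[Si](C(C)C)(C(C)C)C(C)C)cc1O[Si](C(C)C)(C(C)C)C(C)C
F7 | step 11 | 2-{2-[2-bromo-4,6-bis(triisopropylsilyloxy)phenyl]-1,3-dithian-2-yl}-1-ArB-ethan-1-one | CC[Si](CC)(CC)OC(C)(C)/C=C/c1cc(cc(CC=C(C)C)c1OC)C(=O)CC1(SCCCS1)c1c(Br)cc(O[Si](C(C)C)(C(C)C)C(C)C)cc1O[Si](C(C)C)(C(C)C)C(C)C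
F8 | step 7 | racemic 2-chloro-1-ArB-ethanol | CC[Si](CC)(CC)OC(C)(C)/C=C/c1cc(cc(CC=C(C)C)c1OC)C(O)CCl
F9 | step 7 | 2-chloro-1-ArB-ethanone | CC[Si](CC)(CC)OC(C)(C)/C=C/c1cc(cc(CC=C(C)C)c1OC)C(=O)CCl
F10 | step 7 | (R)-2-chloro-1-ArB-ethanol | CC[Si](CC)(CC)OC(C)(C)/C=C/c1cc(cc(CC=C(C)C)c1OC)[C@@H](O)CCl
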